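Follow each mole of E through elm, entry by entry, until the books close.

| setting | elm | maple | cedar |
|---|---|---|---|
| E | 0.23 M | 0.23 M | 0.23 M |
| L | 0.46 mM | 0.46 mM | 0.46 mM |
| temperature | 40 °C | −10 °C | 15 °C |
| time | 2.0 d | 2.0 d | 2.0 d |

    E ⇌ J (K1 = 4.4, k1 = 0.026 /h, Ea1 = 97.0 kJ/mol, ΔH1 = −49.0 kJ/mol)
    E + Z → D + Z, rate k2*[Z]*[E] (k2 = 190 /M/h, Ea2 = 50.0 kJ/mol)
    Z + D → Z.D (k3 = 0.082 /M/h, Ea3 = 83.0 kJ/mol)
    E + L → Z + D (k4 = 0.19 /M/h, Ea4 = 66.0 kJ/mol)
    (constants at 40 °C)

* the flask with the highest amount of D, in percent of the E charged ("all alike" if they lie within 1.5 percentage points) (elm / maple / cedar / all alike)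
* final D, as a percentage of the E charged, in elm
* final D, as a percentage of the E charged, in maple
* final D, as a percentage of the E charged, in cedar

- constants are those at 40 °C; use the activation energies and enthalpies for any other temperature

E is the limiting reagent for D, so the ledger for elm is kept in percent of the E charged.

1. The small entries. In elm, L can hand over at most 0.200 % of the E charged, so D made directly by E + L and D held as Z.D are dropped from the books.

2. The mean of cE. E falls during the elm run from its charge towards little, so the curve is replaced by its mean, taken as 0.115 M, half of the charge.

3. The mean of cZ. At that mean cE, L decays pseudo-first-order in elm with an exponent of 1.05 over 2.0 d. So 35.0 % of L remains, and averaging the rising curve of Z over the run gives 0.175 mM.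

4. The share. This mean cZ turns E into D in elm with a pseudo-first-order constant of 0.0333 /h, larger than the 0.026 /h with which E forms J. The Z-share, the catalytic constant divided by the sum of the catalytic and J-forming constants, is 56.1 % in elm.

5. The closing. E leaves at 0.0593 /h in elm, so the books close with 5.82 % as E, 52.9 % as D and 41.3 % as J. The return from J is left out of these books, but by their close it is not small: the J entry gives back 0.00244 /h of the charge, more than the 0.00151 /h that the E entry sends to J, so the E entry stands on the low side.

6. The error of the mean. This decay gives elm a mean cE of 33.1 % of the charge, lower than the value assumed. So the mean cZ stands on the high side.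

7. The limit of the ledger. The E to J step speeds up by a factor of 1200 from maple to elm, so the mean taken for elm is not carried into the colder flasks, and the reckoning stops here.

The forecast names elm, with D at 51 % in elm, lower than this ledger's entry, 0.09 % in maple and 7.2 % in cedar, on these grounds: “D forms in a race between Z-catalysed conversion and the loss of E to J”.

Elm holds the most D, 50.4 %, more than the 0.0954 % in maple and the 7.76 % in cedar. At 2.00 d elm also holds E at 9.00 % and J at 40.6 %, and D over D plus J reads 55.4 % against a Z-share of 56.1 %. A neighbour of elm charged with 0.092 M of E goes through the same ledger: the exponent is 0.420, the mean cZ 0.0843 mM, the Z-share 38.1 % and the D entry 33.0 %. That neighbour ends with J at 49.5 % and D at 34.6 %.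

The numbers of this flask are made up.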